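In the stirred vessel of the ash run, G stands at twice the L, yet D reads 56% after 3.00 h and 60% after 40.0 h, while Z climbs from 13% to 39%. I read this as follows: G vanishes within hours, partly into D and partly by a loss of its own, and the L it leaves drains slowly to Z.

| setting | ash | alder | oak | Monday's | Tuesday's | Wednesday's |
|---|---|---|---|---|---|---|
| L | 20 mM | 10 mM | 15 mM | 20 mM | 20 mM | 20 mM (fed, over 30 h) |
| G | 40 mM | 40 mM | 40 mM | 40.0 mM (fed, over 30 h) | 40.0 mM | 40.0 mM |
| E | 100 mM | 100 mM | 100 mM | 100 mM | 100 mM | 100 mM |
| remark | run made earlier | run made earlier | run made earlier | all else is in the flask from the start; the feed brings no volume worth counting | everything together at the start | all else is in the flask from the start; the feed brings no volume worth counting |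
| time |  |  |  | 3.0 d | 3.0 d | 3.0 d |

ash run (percent of the L charged)

| time / h | D / % | Z / % |
|---|---|---|
| 3.00 | 56 | 13 |
| 6.00 | 58 | 17 |
| 10.0 | 59 | 24 |
| 15.0 | 58 | 29 |
| 25.0 | 60 | 35 |
| 40.0 | 60 | 39 |

alder run (percent of the L charged)

| time / d | D / % | Z / % |
|---|---|---|
| 0.208 | 67 | 14 |
| 0.333 | 65 | 20 |
| 0.500 | 67 | 24 |
| 0.833 | 66 | 28 |
| 1.67 | 66 | 30 |
| 2.50 | 66 | 31 |

oak run (percent of the L charged)

| time / d | D / % | Z / % |
|---|---|---|
| 0.208 | 64 | 16 |
| 0.333 | 60 | 19 |
| 0.500 | 61 | 25 |
| 0.833 | 63 | 29 |
| 1.67 | 60 | 36 |
| 2.50 | 62 | 36 |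

(standard deviation of a reading: 1.5 percentage points)

- a reading or a percentage of D counts all its forms, free or not

* which flask leads in share of D in D plus Z ("all alike" within 1.5 percentage points) (Monday's / Tuesday's / Wednesday's / all alike)
* share of D in D plus Z at the end, Monday's
* share of D in D plus Z at the end, Tuesday's
* share of D in D plus Z at the end, Wednesday's

Let G reach L in the share cL/(cL + a). Summed over the burst, with the drain to Z neglected, the G charged equals the L turned to D plus a times the natural logarithm of L charged over L left. Ash gives 30.6 mM for a, the break-even amount, the cL at which L and the loss take equal shares of G; it is a selectivity factor written as a concentration. Alder gives 31.0 mM and oak 31.7 mM, so a holds while L changes, at the same E.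

The two amounts to compare are a and the cL that G meets. Tuesday's repeats ash, so its ratio starts at 0.654. In Monday's, L drains with a time of 12.3 h, read from the later part of ash, and the fed G takes L as well, at about the feed rate times cL/a once cL lies well below a. Adding the two losses shortens the time to 7.99 h, so I estimate the ratio at mid-feed near 0.100; this is a rough figure, since the drain time comes from another flask at another moment. In Wednesday's, 2.00 mM of L is in by 3.00 h, a ratio of 0.0654. I therefore put Tuesday's first and Wednesday's last, with Tuesday's at 60.6%, the last ash reading.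

The forecast names Tuesday's, with 28% for Monday's, 59.5% for Tuesday's, which differs from my figure, and 4% for Wednesday's, where “G dies within a few hours while L trickles in”.

The flasks give 24.7% for Monday's, 58.6% for Tuesday's and 5.16% for Wednesday's, so Tuesday's leads.

    L + G → D (k = 0.540 M⁻¹ min⁻¹)
    E + G → Q (k = 0.160 M⁻¹ min⁻¹)
    L + E → Z (k = 0.0210 M⁻¹ min⁻¹)
    G → J (k = 8.70 × 10⁻⁵ min⁻¹)
    L + D ⇌ X, settled at all times (K = 27.0 M⁻¹)

Just after the start of Tuesday's, G goes into Q 1.5 times as fast as into D, and a over the L charged is 1.53. In the same flask with 16 mM of G, D ends at 27.7%, and with a that D accounts for 15.5 mM of G.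

The readings are simulated on assumed constants, and the scatter is random.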